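**Retrosynthetic overview**
1. 12 ⇐ 11: the last step only unmasks the two ring OH groups (tert-butyl vinylogous esters → OH; the OMe groups are untouched).
2. 11 ⇐ 10 ⇐ 9: both quinone rings are built at the same moment by a twofold cyclobutenone → hydroquinone ring expansion (4π opening/6π closure) of the tethered bis(4-alkenyl-4-hydroxycyclobutenone) 9, then oxidation.
3. 9 ⇐ 5 + 2 × 8: the C–Me/C–OMe edge of each ring comes from a β-methoxy-α-methylvinyllithium (from bromide 7, made from acetal 6).
4. 5 ⇐ 1 + 2 × 2: the C14 tether is joined to two squarate units by a double Grignard addition/transposition.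
5. Ring order: the two four-membered rings are bought in 2; the two six-membered rings form together in step 3; no other ring is made.

Assumption: the SMILES has no stereocentre and no stereogenic double bond, so the target is achiral and no asymmetric step is needed; the tether is read as 14 CH2 groups between the two ring carbons.

**Route**

Step 1
Reactants: 1 1,14-dibromotetradecane; 2 di-tert-butyl squarate (2 equiv)
Product: 5 3,3'-(tetradecane-1,14-diyl)bis(4-tert-butoxycyclobut-3-ene-1,2-dione), via di-Grignard reagent 3 (not isolated), via bis(bromomagnesium alkoxide) 4 (not isolated)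
Conditions: Mg, THF, 45 °C; 2 (2.5 equiv), THF, −78 °C; TFAA, −78 °C; aq NaHCO3
Reagents that add atoms: di-tert-butyl squarate (second equivalent of 2), CC(C)(C)OC1=C(OC(C)(C)C)C(=O)C1=O
Why: Each end of the di-Grignard adds 1,2 to a carbonyl of its own molecule of squarate (two molecules of 2 per molecule of 1), then TFAA-triggered ionisation of the carbinol and loss of the tert-butyl cation from the resulting oxocarbenium (squarate-to-cyclobutenedione transposition) gives the 3-alkoxy-4-alkyl dione at both chain ends, and no stereocentre survives.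

Step 2
Reactants: 6 2-bromo-1,1-dimethoxypropane (racemic)
Product: 7 (Z)-2-bromo-1-methoxyprop-1-ene
Conditions: TMSOTf, i-Pr2NEt, CH2Cl2, −20 °C to rt; spinning-band distillation, Z fraction kept
Reagents that add atoms: none
Why: Gassman-type acetal-to-enol-ether elimination (TMSOTf ionises the acetal, the hindered amine removes the α-proton acidified by bromine) gives a Z/E mixture of the enol ether, from which the Z isomer (Br cis to OMe, the only geometry whose lithio derivative is stable) is collected by fractional distillation and the minor E isomer is discarded.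

Step 3
Reactants: 5 3,3'-(tetradecane-1,14-diyl)bis(4-tert-butoxycyclobut-3-ene-1,2-dione); 7 (Z)-2-bromo-1-methoxyprop-1-ene (2 equiv)
Product: 11 3,3'-(tetradecane-1,14-diyl)bis(2-tert-butoxy-5-methoxy-6-methylcyclohexa-2,5-diene-1,4-dione), via vinyllithium 8 (not isolated), via bis-cyclobutenone diol 9 (not isolated), via bis-hydroquinone 10 (not isolated)
Conditions: 7 (2.5 equiv), t-BuLi (5.0 equiv), THF–Et2O, −78 °C; 5, −78 °C; sat. NH4Cl; toluene (0.01 M, base-washed glass), 110 °C; Ag2O, rt
Reagents that add atoms: (Z)-2-bromo-1-methoxyprop-1-ene (second equivalent of 7), CO/C=C(/C)Br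
Why: Br–Li exchange with retention gives the O-chelated cis-β-methoxyvinyllithium, one molecule of which adds to the ketone-like carbonyl next to C–OtBu of each dione unit, and on heating both 4-alkenyl-4-hydroxycyclobutenones open (OH rotating outward) to dienylketenes that undergo 6π-electrocyclisation and enolise to the bis-hydroquinone (Liebeskind–Moore ring expansion, twice in one flask), which Ag2O oxidises to the bis-quinone; this sequence places the chain next to OtBu and Me next to OMe and destroys the carbinol stereocentres of 9.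

Step 4
Reactants: 11 3,3'-(tetradecane-1,14-diyl)bis(2-tert-butoxy-5-methoxy-6-methylcyclohexa-2,5-diene-1,4-dione)
Product: 12 3,3'-(tetradecane-1,14-diyl)bis(2-hydroxy-5-methoxy-6-methylcyclohexa-2,5-diene-1,4-dione)
Conditions: TFA, CH2Cl2, 0 °C to rt
Reagents that add atoms: none
Why: Acidolysis (E1) of the tert-butyl vinylogous ester releases isobutene and the 2-hydroxyquinone while the methyl vinylogous ester is inert to TFA, and the product is achiral.

**Compound list**

1 | 1,14-dibromotetradecane | BrCCCCCCCCCCCCCCBr | starting material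
2 | di-tert-butyl squarate (3,4-di-tert-butoxycyclobut-3-ene-1,2-dione) | CC(C)(C)OC1=C(OC(C)(C)C)C(=O)C1=O | starting material
3 | tetradecane-1,14-diylbis(magnesium bromide) | Br[Mg]CCCCCCCCCCCCCC[Mg]Br | intermediate
4 | bis(bromomagnesium alkoxide) of 1,14-bis(2,3-di-tert-butoxy-1-hydroxy-4-oxocyclobut-2-en-1-yl)tetradecane (carbinol centres unassigned, mixture) | CC(C)(C)OC1=C(OC(C)(C)C)C(O[Mg]Br)(CCCCCCCCCCCCCCC2(O[Mg]Br)C(OC(C)(C)C)=C(OC(C)(C)C)C2=O)C1=O | intermediate
5 | 3,3'-(tetradecane-1,14-diyl)bis(4-tert-butoxycyclobut-3-ene-1,2-dione) | CC(C)(C)OC1=C(CCCCCCCCCCCCCCC2=C(OC(C)(C)C)C(=O)C2=O)C(=O)C1=O | intermediate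
6 | 2-bromo-1,1-dimethoxypropane (racemic) | CC(Br)C(OC)OC | starting material
7 | (Z)-2-bromo-1-methoxyprop-1-ene (Br cis to OMe) | CO/C=C(/C)Br | intermediate
8 | (1-methoxyprop-1-en-2-yl)lithium with Li cis to OMe (formally E, because C outranks Li) | CO/C=C(/C)[Li] | intermediate
9 | 2,2'-(tetradecane-1,14-diyl)bis{3-tert-butoxy-4-hydroxy-4-[(Z)-1-methoxyprop-1-en-2-yl]cyclobut-2-en-1-one} (carbinol centres unassigned, mixture) | CO/C=C(/C)C1(O)C(OC(C)(C)C)=C(CCCCCCCCCCCCCCC2=C(OC(C)(C)C)C(O)(/C(C)=C\OC)C2=O)C1=O | intermediate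
10 | 1,14-bis(2-tert-butoxy-3,6-dihydroxy-5-methoxy-4-methylphenyl)tetradecane | COc1c(C)c(O)c(OC(C)(C)C)c(CCCCCCCCCCCCCCc2c(O)c(OC)c(C)c(O)c2OC(C)(C)C)c1O | intermediate
11 | 3,3'-(tetradecane-1,14-diyl)bis(2-tert-butoxy-5-methoxy-6-methylcyclohexa-2,5-diene-1,4-dione) | COC1=C(C)C(=O)C(OC(C)(C)C)=C(CCCCCCCCCCCCCCC2=C(OC(C)(C)C)C(=O)C(C)=C(OC)C2=O)C1=O | intermediate
12 | 3,3'-(tetradecane-1,14-diyl)bis(2-hydroxy-5-methoxy-6-methylcyclohexa-2,5-diene-1,4-dione), CNP0278640.0 | COC1=C(C)C(=O)C(O)=C(CCCCCCCCCCCCCCC2=C(O)C(=O)C(C)=C(OC)C2=O)C1=O | target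

**Step count and risks**

Total steps: 4. Longest linear sequence: 3 (steps 1, 3, 4; step 2 is a one-step side branch).

Most likely to fail, in this order:

Step 3. The vinyllithium must be isomerically clean, the bis-adduct 9 is an acid-sensitive enol ether/tertiary alcohol, and the cyclohexadienone formed after 6π closure can lose MeOH instead of enolising. Fallback: it sets out from 5 and comes back at 11, bringing the methoxy group in after the ring expansion instead of on the vinyl reagent. Commercial isopropenylmagnesium bromide (THF, −78 °C) adds to 5 to give 2,2'-(tetradecane-1,14-diyl)bis[3-tert-butoxy-4-hydroxy-4-(prop-1-en-2-yl)cyclobut-2-en-1-one] F1. Heating in toluene at 110 °C gives 1,14-bis(2-tert-butoxy-3,6-dihydroxy-4-methylphenyl)tetradecane F2, and Ag2O gives 3,3'-(tetradecane-1,14-diyl)bis(2-tert-butoxy-6-methyl-1,4-benzoquinone) F3, which has one free ring position per quinone. Br2 in CH2Cl2 at −78 °C followed by Et3N gives 3,3'-(tetradecane-1,14-diyl)bis(5-bromo-2-tert-butoxy-6-methyl-1,4-benzoquinone) F4. NaOMe in MeOH/THF at 0 °C replaces bromide by addition–elimination and delivers 11.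

Step 2. The elimination gives both alkene isomers, and any E isomer carried into step 3 decomposes to propyne-derived nucleophiles. Fallback: it sets out from 7, taken as the undistilled Z/E elimination product, and comes back at 8, purifying the geometry through an isolable tin reagent instead of by distillation. The crude bromide is lithiated with t-BuLi at −78 °C and quenched with Bu3SnCl; only the cis-lithio species survives to give (Z)-tributyl(1-methoxyprop-1-en-2-yl)stannane F5, which is freed from the decomposition products of the E series by distillation and chromatography. Sn–Li exchange with n-BuLi in THF at −78 °C then regenerates 8 as a single isomer for step 3.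

Step 1. The di-Grignard may couple or add twice, and the tert-butyl vinylogous ester may not survive the TFAA transposition. Fallback: it sets out from 1 (as its di-Grignard 3) and comes back at 12, changing the masked hydroxyl to an acid-robust isopropyl ether. Addition of 3 to commercial diisopropyl squarate and NH4Cl quench give 1,14-bis(1-hydroxy-2,3-diisopropoxy-4-oxocyclobut-2-en-1-yl)tetradecane F6. Catalytic conc. HCl in CH2Cl2 converts it to 3,3'-(tetradecane-1,14-diyl)bis(4-isopropoxycyclobut-3-ene-1,2-dione) F7. Reaction with 8 as in step 3 gives 2,2'-(tetradecane-1,14-diyl)bis{4-hydroxy-3-isopropoxy-4-[(Z)-1-methoxyprop-1-en-2-yl]cyclobut-2-en-1-one} F8. Thermolysis gives 1,14-bis(3,6-dihydroxy-2-isopropoxy-5-methoxy-4-methylphenyl)tetradecane F9, and Ag2O gives 3,3'-(tetradecane-1,14-diyl)bis(2-isopropoxy-5-methoxy-6-methyl-1,4-benzoquinone) F10. BCl3 in CH2Cl2 (−78 to 0 °C) then cleaves the secondary alkyl ether in preference to the methyl ether and gives 12.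

**Further compounds**

F1 | step 3 | 2,2'-(tetradecane-1,14-diyl)bis[3-tert-butoxy-4-hydroxy-4-(prop-1-en-2-yl)cyclobut-2-en-1-one] | CC(=C)C1(O)C(OC(C)(C)C)=C(CCCCCCCCCCCCCCC2=C(OC(C)(C)C)C(O)(C(C)=C)C2=O)C1=O
F2 | step 3 | 1,14-bis(2-tert-butoxy-3,6-dihydroxy-4-methylphenyl)tetradecane | Cc1cc(O)c(CCCCCCCCCCCCCCc2c(O)cc(C)c(O)c2OC(C)(C)C)c(OC(C)(C)C)c1O
F3 | step 3 | 3,3'-(tetradecane-1,14-diyl)bis(2-tert-butoxy-6-methyl-1,4-benzoquinone) | CC1=CC(=O)C(CCCCCCCCCCCCCCC2=C(OC(C)(C)C)C(=O)C(C)=CC2=O)=C(OC(C)(C)C)C1=O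
F4 | step 3 | 3,3'-(tetradecane-1,14-diyl)bis(5-bromo-2-tert-butoxy-6-methyl-1,4-benzoquinone) | CC1=C(Br)C(=O)C(CCCCCCCCCCCCCCC2=C(OC(C)(C)C)C(=O)C(C)=C(Br)C2=O)=C(OC(C)(C)C)C1=O
F5 | step 2 | (Z)-tributyl(1-methoxyprop-1-en-2-yl)stannane | CO/C=C(/C)[Sn](CCCC)(CCCC)CCCC
F6 | step 1 | 1,14-bis(1-hydroxy-2,3-diisopropoxy-4-oxocyclobut-2-en-1-yl)tetradecane | CC(C)OC1=C(OC(C)C)C(O)(CCCCCCCCCCCCCCC2(O)C(OC(C)C)=C(OC(C)C)C2=O)C1=O
F7 | step 1 | 3,3'-(tetradecane-1,14-diyl)bis(4-isopropoxycyclobut-3-ene-1,2-dione) | CC(C)OC1=C(CCCCCCCCCCCCCCC2=C(OC(C)C)C(=O)C2=O)C(=O)C1=O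
F8 | step 1 | 2,2'-(tetradecane-1,14-diyl)bis{4-hydroxy-3-isopropoxy-4-[(Z)-1-methoxyprop-1-en-2-yl]cyclobut-2-en-1-one} | CO/C=C(/C)C1(O)C(OC(C)C)=C(CCCCCCCCCCCCCCC2=C(OC(C)C)C(O)(/C(C)=C\OC)C2=O)C1=O
F9 | step 1 | 1,14-bis(3,6-dihydroxy-2-isopropoxy-5-methoxy-4-methylphenyl)tetradecane | COc1c(C)c(O)c(OC(C)C)c(CCCCCCCCCCCCCCc2c(O)c(OC)c(C)c(O)c2OC(C)C)c1O
F10 | step 1 | 3,3'-(tetradecane-1,14-diyl)bis(2-isopropoxy-5-methoxy-6-methyl-1,4-benzoquinone) | COC1=C(C)C(=O)C(OC(C)C)=C(CCCCCCCCCCCCCCC2=C(OC(C)C)C(=O)C(C)=C(OC)C2=O)C1=O
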